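**Strategy.** The route rests on cutting two bonds around the ring fusion: C10–CH3 and C5–C6 (eudesmane numbering). Because C10 is the β-carbon and C5 the α-carbon of a C4 carbonyl in ring A, a 3-substituted cyclohexenone whose side chain carries C9–C6 and ends in a C6 iodide can accept the angular methyl by catalytic asymmetric conjugate addition and then, as the C4–C5 enolate, close ring B on C6. One operation should create both bonds, ring B, the quaternary C10 and the cis junction at C5. The precursor comes from an auxiliary-controlled syn-aldol reaction (C7, C8) and Birch unmasking of the enone; the C4 ketone later anchors the C3 and C4 oxygens.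

Key step: step 6

Remarks on the chemistry:
- Numbering is that of eudesmane: ring A = C1–C5 and C10, ring B = C5–C10; C3 carries the angelate, C4 the methyl and acetate, C7 the isopropyl group, C8 the ketone, C10 the angular methyl. α/β refer to the drawing with the C10 methyl β.
- The target is 3α-angeloyloxy, 4α-acetoxy, 4β-methyl, 5β-H, 7β-isopropyl, 10β-methyl (3R,4S,5S,7R,10R), a cis-decalin.
- The side-chain centres of the iodo enone are set as (2S,3R) so that isopropyl (7β) and silyloxy (8α) are both equatorial in the product chair. That chair has C9 axial on ring A, which shields the α face of C4 in the later steps.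
- Assumption: L* is a 2,2'-biphenol-derived phosphoramidite of a bis(1-arylethyl)amine; its sense of induction is taken to follow simple 3-alkylcyclohexenones, and the enantiomer that delivers methyl to the Si face of C10 is the one meant.

**Route**

Step 1
Reactants: 1 (4R)-4-benzyl-3-(3-methylbutanoyl)-1,3-oxazolidin-2-one; 2 (3-methoxyphenyl)acetaldehyde
Product: 4 (4R)-4-benzyl-3-[(2R,3S)-3-hydroxy-4-(3-methoxyphenyl)-2-(propan-2-yl)butanoyl]-1,3-oxazolidin-2-one, via boron enolate 3 (not isolated)
Conditions: Bu2BOTf, iPr2NEt, CH2Cl2, 0 °C; then 2, −78 → 0 °C; H2O2, pH 7 buffer, MeOH, 0 °C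
Reagents that add atoms: none
Why: Evans syn-aldol reaction, in which the (Z)-boron enolate 3 adds through a closed chair transition state whose face is fixed by the (R)-benzyl auxiliary, so C7 and C8 should be set together as the required syn pair.

Step 2
Reactants: 4 (4R)-4-benzyl-3-[(2R,3S)-3-hydroxy-4-(3-methoxyphenyl)-2-(propan-2-yl)butanoyl]-1,3-oxazolidin-2-one
Product: 5 (4R)-4-benzyl-3-[(2R,3S)-3-(tert-butyldimethylsilyloxy)-4-(3-methoxyphenyl)-2-(propan-2-yl)butanoyl]-1,3-oxazolidin-2-one
Conditions: TBSOTf, 2,6-lutidine, CH2Cl2, −78 → 0 °C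
Reagents that add atoms: tert-butyldimethylsilyl trifluoromethanesulfonate, CC(C)(C)[Si](C)(C)OS(=O)(=O)C(F)(F)F
Why: Silyl ether formation with a silyl triflate is a standard protection of a hindered secondary alcohol; it blocks retro-aldol cleavage and touches no stereocentre.

Step 3
Reactants: 5 (4R)-4-benzyl-3-[(2R,3S)-3-(tert-butyldimethylsilyloxy)-4-(3-methoxyphenyl)-2-(propan-2-yl)butanoyl]-1,3-oxazolidin-2-one
Product: 6 (2S,3S)-3-(tert-butyldimethylsilyloxy)-4-(3-methoxyphenyl)-2-(propan-2-yl)butan-1-ol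
Conditions: LiBH4, MeOH (1 equiv), THF, 0 °C → rt
Reagents that add atoms: none
Why: Reductive cleavage of the N-acyl oxazolidinone with LiBH4 should release the primary C6 alcohol and the auxiliary without epimerising C7 (the descriptor changes only because of CIP priorities).

Step 4
Reactants: 6 (2S,3S)-3-(tert-butyldimethylsilyloxy)-4-(3-methoxyphenyl)-2-(propan-2-yl)butan-1-ol
Product: 8 3-[(2S,3S)-2-(tert-butyldimethylsilyloxy)-3-(hydroxymethyl)-4-methylpentyl]cyclohex-2-en-1-one, via dihydroanisole 7 (not isolated)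
Conditions: Li, NH3 (l), t-BuOH, THF, −78 °C; NH4Cl; then 1 M HCl, THF, 0 °C → rt
Reagents that add atoms: water, O
Why: Birch reduction of the meta-alkyl anisole gives the 2,5-dihydro enol ether 7, and mild acid hydrolysis with migration of the double bond into conjugation unmasks the 3-alkylcyclohex-2-enone, while the homobenzylic silyl ether and the remote stereocentres should be unaffected at low temperature and short acid contact.

Step 5
Reactants: 8 3-[(2S,3S)-2-(tert-butyldimethylsilyloxy)-3-(hydroxymethyl)-4-methylpentyl]cyclohex-2-en-1-one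
Product: 9 3-[(2S,3R)-2-(tert-butyldimethylsilyloxy)-3-(iodomethyl)-4-methylpentyl]cyclohex-2-en-1-one
Conditions: I2, PPh3, imidazole, CH2Cl2, 0 °C → rt
Reagents that add atoms: iodine, II
Why: Appel iodination converts the primary alcohol into the primary iodide under neutral conditions that spare the enone and the silyl ether; substitution is at CH2, so no stereocentre changes.

Step 6
Reactants: 9 3-[(2S,3R)-2-(tert-butyldimethylsilyloxy)-3-(iodomethyl)-4-methylpentyl]cyclohex-2-en-1-one; 10 trimethylaluminium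
Product: 12 (4aR,6S,7R,8aS)-6-(tert-butyldimethylsilyloxy)-4a-methyl-7-(propan-2-yl)octahydronaphthalen-1(2H)-one (cis-fused; eudesmane C4 ketone), via aluminium enolate 11 (not isolated)
Conditions: Cu(O2CC4H3S) (copper thiophene-2-carboxylate, monovalent copper; 5 mol %), phosphoramidite L* (10 mol %), Me3Al (1.5 equiv), Et2O, −30 °C; then MeLi (1.5 equiv), THF–DMPU, −30 °C → rt
Reagents that add atoms: none
Why: The chiral copper–phosphoramidite complex takes methyl from Me3Al and delivers it 1,4 to C10, giving the dimethylaluminium enolate 11 across C4–C5; MeLi converts this into the more nucleophilic aluminate, whose carbon C5 displaces iodide at C6 in an intramolecular SN2 reaction. The closest known chemistry is copper-catalysed asymmetric conjugate methylation of 3-alkylcyclohexenones with alkylation of the aluminium enolate after MeLi activation, together with Michael-initiated ring closures that give cis-decalones. Ring B closes in the 6-(enolexo)-exo-tet mode. C10 (R) is set by the ligand, which selects the Si face; C5 (S) follows because a four-carbon tether on C10 can only reach the enolate face on which it sits, so the junction must be cis. Closure should run through the array that leads to the chair with the C7 isopropyl and C8 silyloxy groups equatorial. The step needs 1,4-addition over 1,2-addition and over attack at the iodide (copper catalysis at low temperature; Me3Al does not couple with a primary iodide) and C-alkylation at C5 only (the enolate is formed regiospecifically and O-alkylation or attack from C3 would need a medium ring), and MeLi is limited to the amount of aluminium so that none remains to add to the new ketone.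

Step 7
Reactants: 12 (4aR,6S,7R,8aS)-6-(tert-butyldimethylsilyloxy)-4a-methyl-7-(propan-2-yl)octahydronaphthalen-1(2H)-one
Product: 14 (2S,4aR,6S,7R,8aS)-6-(tert-butyldimethylsilyloxy)-2-hydroxy-4a-methyl-7-(propan-2-yl)octahydronaphthalen-1(2H)-one (3β-hydroxy in eudesmane numbering), via potassium enolate 13 (not isolated)
Conditions: KN(SiMe3)2, THF, −78 °C; 3-phenyl-2-(phenylsulfonyl)oxaziridine, −78 °C; NH4Cl (aq)
Reagents that add atoms: 3-phenyl-2-(phenylsulfonyl)oxaziridine, O=S(=O)(c1ccccc1)N1OC1c1ccccc1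
Why: Davis oxidation, in which the base removes a proton from the C3 methylene (kinetic side; C5 is a hindered methine) and enolate 13 is hydroxylated axially on the open β face, so mainly the 3β-alcohol is expected; either epimer serves because this centre is reset in steps 9 and 10.

Step 8
Reactants: 14 (2S,4aR,6S,7R,8aS)-6-(tert-butyldimethylsilyloxy)-2-hydroxy-4a-methyl-7-(propan-2-yl)octahydronaphthalen-1(2H)-one
Product: 15 (1S,2S,4aR,6S,7R,8aS)-6-(tert-butyldimethylsilyloxy)-1,4a-dimethyl-7-(propan-2-yl)decahydronaphthalene-1,2-diol (3β,4α-diol with 4β-methyl)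
Conditions: MeMgBr (4 equiv), CeCl3, THF, −78 → 0 °C; NH4Cl (aq)
Reagents that add atoms: methylmagnesium bromide, C[Mg]Br
Why: Grignard 1,2-addition promoted by CeCl3, in which axial approach to C4 on the α face is barred by the syn-axial C9 methylene of ring B, so methyl should enter equatorially from the β face and give the 4β-methyl 4α-carbinol (C4 S), the cerium reagent suppressing enolisation.

Step 9
Reactants: 15 (1S,2S,4aR,6S,7R,8aS)-6-(tert-butyldimethylsilyloxy)-1,4a-dimethyl-7-(propan-2-yl)decahydronaphthalene-1,2-diol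
Product: 16 (1S,4aR,6S,7R,8aS)-6-(tert-butyldimethylsilyloxy)-1-hydroxy-1,4a-dimethyl-7-(propan-2-yl)octahydronaphthalen-2(1H)-one (C3 ketone)
Conditions: (COCl)2, DMSO, CH2Cl2, −78 °C; Et3N, −78 → −20 °C
Reagents that add atoms: none
Why: Swern oxidation converts the secondary C3 alcohol into the ketone while the tertiary C4 alcohol cannot be oxidised and activated DMSO does not cleave the glycol; the C3 centre is erased on purpose.

Step 10
Reactants: 16 (1S,4aR,6S,7R,8aS)-6-(tert-butyldimethylsilyloxy)-1-hydroxy-1,4a-dimethyl-7-(propan-2-yl)octahydronaphthalen-2(1H)-one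
Product: 17 (1S,2R,4aR,6S,7R,8aS)-6-(tert-butyldimethylsilyloxy)-1,4a-dimethyl-7-(propan-2-yl)decahydronaphthalene-1,2-diol (3α,4α-diol)
Conditions: NaBH4, MeOH–CH2Cl2, −40 °C
Reagents that add atoms: none
Why: Borohydride reduction, in which the small hydride should attack C3 axially from the β face, anti to the axial C4–O bond, to give the equatorial 3α-alcohol (C3 R) cis to the C4 hydroxyl.

Step 11
Reactants: 17 (1S,2R,4aR,6S,7R,8aS)-6-(tert-butyldimethylsilyloxy)-1,4a-dimethyl-7-(propan-2-yl)decahydronaphthalene-1,2-diol; 18 angelic acid [(2Z)-2-methylbut-2-enoic acid]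
Product: 19 (1S,2R,4aR,6S,7R,8aS)-6-(tert-butyldimethylsilyloxy)-1-hydroxy-1,4a-dimethyl-7-(propan-2-yl)decahydronaphthalen-2-yl (2Z)-2-methylbut-2-enoate
Conditions: 18, 2,4,6-trichlorobenzoyl chloride, Et3N, toluene, rt; then 17, 80 °C
Reagents that add atoms: none
Why: Yamaguchi esterification through the mixed trichlorobenzoic anhydride should acylate only the secondary C3 hydroxyl (the tertiary one is too hindered) and, run without a nucleophilic catalyst, keep the Z geometry of the angelate.

Step 12
Reactants: 19 (1S,2R,4aR,6S,7R,8aS)-6-(tert-butyldimethylsilyloxy)-1-hydroxy-1,4a-dimethyl-7-(propan-2-yl)decahydronaphthalen-2-yl (2Z)-2-methylbut-2-enoate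
Product: 20 (1S,2R,4aR,6S,7R,8aS)-1-acetoxy-6-(tert-butyldimethylsilyloxy)-1,4a-dimethyl-7-(propan-2-yl)decahydronaphthalen-2-yl (2Z)-2-methylbut-2-enoate
Conditions: Ac2O, DMAP, Et3N, CH2Cl2, 40 °C
Reagents that add atoms: acetic anhydride, CC(=O)OC(C)=O
Why: DMAP-catalysed acylation of the remaining tertiary alcohol with acetic anhydride should give the C4 acetate; the angeloyl group already sits on the thermodynamically preferred secondary oxygen, so acyl exchange is not expected, and the silyl ether is stable.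

Step 13
Reactants: 20 (1S,2R,4aR,6S,7R,8aS)-1-acetoxy-6-(tert-butyldimethylsilyloxy)-1,4a-dimethyl-7-(propan-2-yl)decahydronaphthalen-2-yl (2Z)-2-methylbut-2-enoate
Product: 21 (1S,2R,4aR,6S,7R,8aS)-1-acetoxy-6-hydroxy-1,4a-dimethyl-7-(propan-2-yl)decahydronaphthalen-2-yl (2Z)-2-methylbut-2-enoate
Conditions: HF·pyridine, pyridine, THF, 0 °C → rt
Reagents that add atoms: none
Why: Fluoride cleavage of the silyl ether with buffered HF·pyridine should free the C8 alcohol without touching the two esters, and no acyl shift is possible because no other hydroxyl is free.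

Step 14
Reactants: 21 (1S,2R,4aR,6S,7R,8aS)-1-acetoxy-6-hydroxy-1,4a-dimethyl-7-(propan-2-yl)decahydronaphthalen-2-yl (2Z)-2-methylbut-2-enoate
Product: 22 (1S,2R,4aR,7R,8aS)-1-acetoxy-1,4a-dimethyl-6-oxo-7-(propan-2-yl)decahydronaphthalen-2-yl (2Z)-2-methylbut-2-enoate (target)
Conditions: Dess–Martin periodinane, NaHCO3, CH2Cl2, rt
Reagents that add atoms: none
Why: Dess–Martin oxidation of the secondary C8 alcohol gives the ketone under buffered conditions; C7 (R) already holds the isopropyl group equatorial, which is the thermodynamically preferred arrangement next to the new carbonyl, so no epimerisation is needed.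

**Compound list**

1 | (4R)-4-benzyl-3-(3-methylbutanoyl)-1,3-oxazolidin-2-one | CC(C)CC(=O)N1[C@H](Cc2ccccc2)COC1=O | starting material
2 | (3-methoxyphenyl)acetaldehyde | COc1cccc(CC=O)c1 | starting material
3 | (Z)-dibutylboron enolate of 1 | CCCCB(CCCC)O/C(=C\C(C)C)N1[C@H](Cc2ccccc2)COC1=O | intermediate
4 | (4R)-4-benzyl-3-[(2R,3S)-3-hydroxy-4-(3-methoxyphenyl)-2-(propan-2-yl)butanoyl]-1,3-oxazolidin-2-one | COc1cccc(C[C@H](O)[C@@H](C(C)C)C(=O)N2[C@H](Cc3ccccc3)COC2=O)c1 | intermediate
5 | (4R)-4-benzyl-3-[(2R,3S)-3-(tert-butyldimethylsilyloxy)-4-(3-methoxyphenyl)-2-(propan-2-yl)butanoyl]-1,3-oxazolidin-2-one | COc1cccc(C[C@H](O[Si](C)(C)C(C)(C)C)[C@@H](C(C)C)C(=O)N2[C@H](Cc3ccccc3)COC2=O)c1 | intermediate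
6 | (2S,3S)-3-(tert-butyldimethylsilyloxy)-4-(3-methoxyphenyl)-2-(propan-2-yl)butan-1-ol | COc1cccc(C[C@H](O[Si](C)(C)C(C)(C)C)[C@@H](C(C)C)CO)c1 | intermediate
7 | (2S,3S)-3-(tert-butyldimethylsilyloxy)-4-(5-methoxycyclohexa-1,4-dien-1-yl)-2-(propan-2-yl)butan-1-ol | COC1=CCC=C(C[C@H](O[Si](C)(C)C(C)(C)C)[C@@H](C(C)C)CO)C1 | intermediate
8 | 3-[(2S,3S)-2-(tert-butyldimethylsilyloxy)-3-(hydroxymethyl)-4-methylpentyl]cyclohex-2-en-1-one | O=C1C=C(C[C@H](O[Si](C)(C)C(C)(C)C)[C@@H](C(C)C)CO)CCC1 | intermediate
9 | 3-[(2S,3R)-2-(tert-butyldimethylsilyloxy)-3-(iodomethyl)-4-methylpentyl]cyclohex-2-en-1-one | O=C1C=C(C[C@H](O[Si](C)(C)C(C)(C)C)[C@H](CI)C(C)C)CCC1 | intermediate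
10 | trimethylaluminium | C[Al](C)C | starting material
11 | dimethylaluminium enolate (C4=C5) of (3R)-3-[(2S,3R)-2-(tert-butyldimethylsilyloxy)-3-(iodomethyl)-4-methylpentyl]-3-methylcyclohexanone | C[Al](C)OC1=C[C@@](C)(C[C@H](O[Si](C)(C)C(C)(C)C)[C@H](CI)C(C)C)CCC1 | intermediate
12 | (4aR,6S,7R,8aS)-6-(tert-butyldimethylsilyloxy)-4a-methyl-7-(propan-2-yl)octahydronaphthalen-1(2H)-one | C1CC[C@]2(C)C[C@H](O[Si](C)(C)C(C)(C)C)[C@@H](C(C)C)C[C@@H]2C1=O | intermediate
13 | potassium enolate (C3=C4) of 12 | [K+].[O-]C1=CCC[C@]2(C)C[C@H](O[Si](C)(C)C(C)(C)C)[C@@H](C(C)C)C[C@H]12 | intermediate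
14 | (2S,4aR,6S,7R,8aS)-6-(tert-butyldimethylsilyloxy)-2-hydroxy-4a-methyl-7-(propan-2-yl)octahydronaphthalen-1(2H)-one (3β epimer drawn) | O[C@H]1CC[C@]2(C)C[C@H](O[Si](C)(C)C(C)(C)C)[C@@H](C(C)C)C[C@@H]2C1=O | intermediate
15 | (1S,2S,4aR,6S,7R,8aS)-6-(tert-butyldimethylsilyloxy)-1,4a-dimethyl-7-(propan-2-yl)decahydronaphthalene-1,2-diol | O[C@H]1CC[C@]2(C)C[C@H](O[Si](C)(C)C(C)(C)C)[C@@H](C(C)C)C[C@@H]2[C@]1(C)O | intermediate
16 | (1S,4aR,6S,7R,8aS)-6-(tert-butyldimethylsilyloxy)-1-hydroxy-1,4a-dimethyl-7-(propan-2-yl)octahydronaphthalen-2(1H)-one | O=C1CC[C@]2(C)C[C@H](O[Si](C)(C)C(C)(C)C)[C@@H](C(C)C)C[C@@H]2[C@]1(C)O | intermediate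
17 | (1S,2R,4aR,6S,7R,8aS)-6-(tert-butyldimethylsilyloxy)-1,4a-dimethyl-7-(propan-2-yl)decahydronaphthalene-1,2-diol | O[C@@H]1CC[C@]2(C)C[C@H](O[Si](C)(C)C(C)(C)C)[C@@H](C(C)C)C[C@@H]2[C@]1(C)O | intermediate
18 | angelic acid, (2Z)-2-methylbut-2-enoic acid | C/C=C(/C)C(=O)O | starting material
19 | (1S,2R,4aR,6S,7R,8aS)-6-(tert-butyldimethylsilyloxy)-1-hydroxy-1,4a-dimethyl-7-(propan-2-yl)decahydronaphthalen-2-yl (2Z)-2-methylbut-2-enoate | C/C=C(/C)C(=O)O[C@@H]1CC[C@]2(C)C[C@H](O[Si](C)(C)C(C)(C)C)[C@@H](C(C)C)C[C@@H]2[C@]1(C)O | intermediate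
20 | (1S,2R,4aR,6S,7R,8aS)-1-acetoxy-6-(tert-butyldimethylsilyloxy)-1,4a-dimethyl-7-(propan-2-yl)decahydronaphthalen-2-yl (2Z)-2-methylbut-2-enoate | C/C=C(/C)C(=O)O[C@@H]1CC[C@]2(C)C[C@H](O[Si](C)(C)C(C)(C)C)[C@@H](C(C)C)C[C@@H]2[C@]1(C)OC(C)=O | intermediate
21 | (1S,2R,4aR,6S,7R,8aS)-1-acetoxy-6-hydroxy-1,4a-dimethyl-7-(propan-2-yl)decahydronaphthalen-2-yl (2Z)-2-methylbut-2-enoate | C/C=C(/C)C(=O)O[C@@H]1CC[C@]2(C)C[C@H](O)[C@@H](C(C)C)C[C@@H]2[C@]1(C)OC(C)=O | intermediate
22 | (1S,2R,4aR,7R,8aS)-1-acetoxy-1,4a-dimethyl-6-oxo-7-(propan-2-yl)decahydronaphthalen-2-yl (2Z)-2-methylbut-2-enoate | C/C=C(/C)C(=O)O[C@@H]1CC[C@]2(C)CC(=O)[C@@H](C(C)C)C[C@@H]2[C@]1(C)OC(C)=O | target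

**Step count and risks**

Total steps: 14. Longest linear sequence: 14 steps (1 and 2 to 22).

The three steps most likely to fail:

Step 6. The ring closure may be slow, because the iodide is β-branched and because the chair–chair array with the new bond axial on ring A would force both chain substituents axial, so the ring has to close through the less ideal half-chair with the tether pseudoaxial on C10. Proton transfer, intermolecular alkylation or addition of a methyl-metal species to the product could then compete, and facial control at C10 could be incomplete. The fallback sets out from 9 and separates the two events. The same copper-catalysed methylation is run, but the aluminium enolate is silylated (TMSOTf, Et2O, −30 °C) and the trimethylsilyl enol ether of (3R)-3-[(2S,3R)-2-(tert-butyldimethylsilyloxy)-3-(iodomethyl)-4-methylpentyl]-3-methylcyclohexanone F1 is isolated. MeLi in THF then releases the lithium enolate free of aluminium, and DMPU or HMPA drives the 6-(enolexo)-exo-tet alkylation. The fallback comes back to the route at 12.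

Step 12. Acylation of the crowded axial tertiary hydroxyl may stall, and long heating with amine base may isomerise the angelate to the tiglate. The fallback sets out from 19 and moves the acetylation to the end. HF·pyridine removes the silyl ether to give the 4,8-diol 3-angelate F2. Dess–Martin oxidation of the secondary C8 alcohol gives the 8-keto 4-hydroxy 3-angelate F3. The tertiary alcohol is then acetylated with Ac2O under Lewis acid activation (Sc(OTf)3 cat., MeCN, −20 °C), a method known to acylate tertiary alcohols. The fallback comes back to the route at 22.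

Step 8. The hindered α-oxido ketone may be deprotonated instead of attacked, or facial control may erode because the axial 3β-alkoxide crowds the β face. The fallback sets out from 12 and builds the C4 methyl and both oxygens differently:
- The kinetic enol triflate F4 is formed (KN(SiMe3)2, PhNTf2, THF, −78 °C).
- Coupling with Me2CuLi gives the C3=C4 alkene carrying the C4 methyl, F5.
- Woodward cis-hydroxylation (I2, AgOAc, AcOH; then wet AcOH, heat) is applied: iodonium formation on the open β face and acetate attack at C4 from the α face give the trans-diaxial 3β-iodo 4α-acetate F6; acetoxonium participation with inversion at C3 and hydrolysis give the α-face cis hydroxy acetate F7.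
- Methanolysis (K2CO3, MeOH) gives the diol.

The fallback comes back to the route at 17.

**Further compounds**

F1 | step 6 | trimethylsilyl enol ether (C4=C5) of (3R)-3-[(2S,3R)-2-(tert-butyldimethylsilyloxy)-3-(iodomethyl)-4-methylpentyl]-3-methylcyclohexanone | C[Si](C)(C)OC1=C[C@@](C)(C[C@H](O[Si](C)(C)C(C)(C)C)[C@H](CI)C(C)C)CCC1
F2 | step 12 | (1S,2R,4aR,6S,7R,8aS)-1,6-dihydroxy-1,4a-dimethyl-7-(propan-2-yl)decahydronaphthalen-2-yl (2Z)-2-methylbut-2-enoate | C/C=C(/C)C(=O)O[C@@H]1CC[C@]2(C)C[C@H](O)[C@@H](C(C)C)C[C@@H]2[C@]1(C)O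
F3 | step 12 | (1S,2R,4aR,7R,8aS)-1-hydroxy-1,4a-dimethyl-6-oxo-7-(propan-2-yl)decahydronaphthalen-2-yl (2Z)-2-methylbut-2-enoate | C/C=C(/C)C(=O)O[C@@H]1CC[C@]2(C)CC(=O)[C@@H](C(C)C)C[C@@H]2[C@]1(C)O
F4 | step 8 | (4aR,6S,7R,8aS)-6-(tert-butyldimethylsilyloxy)-4a-methyl-7-(propan-2-yl)-3,4,4a,5,6,7,8,8a-octahydronaphthalen-1-yl trifluoromethanesulfonate | O=S(=O)(OC1=CCC[C@]2(C)C[C@H](O[Si](C)(C)C(C)(C)C)[C@@H](C(C)C)C[C@H]12)C(F)(F)F
F5 | step 8 | 8α-(tert-butyldimethylsilyloxy)-5β-H-eudesm-3-ene (C3=C4 alkene with the C4 methyl; 7β-isopropyl, 10β-methyl) | CC1=CCC[C@]2(C)C[C@H](O[Si](C)(C)C(C)(C)C)[C@@H](C(C)C)C[C@H]12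
F6 | step 8 | 4α-acetoxy-8α-(tert-butyldimethylsilyloxy)-3β-iodo-5β-H-eudesmane | I[C@H]1CC[C@]2(C)C[C@H](O[Si](C)(C)C(C)(C)C)[C@@H](C(C)C)C[C@@H]2[C@]1(C)OC(C)=O
F7 | step 8 | 4α-acetoxy-8α-(tert-butyldimethylsilyloxy)-5β-H-eudesman-3α-ol | O[C@@H]1CC[C@]2(C)C[C@H](O[Si](C)(C)C(C)(C)C)[C@@H](C(C)C)C[C@@H]2[C@]1(C)OC(C)=O
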